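Readings and results come from a simulation for substances that don't exist; noise was put on by code.

Don't draw the rising monomer in chains straight on past the last reading; work with the free monomer left, and reckon what can still enter chains as a share of that.

| flask | free monomer | transfer agent | pre-initiator | remark | time |
|---|---|---|---|---|---|
| Tuesday's | 0.013 M | 0.60 mM | 100 µM | run made earlier |  |
| Monday's | 0.030 M | 0.60 mM | 100 µM | run made earlier |  |
| Wednesday's | 0.020 M | 0.60 mM | 150 µM | run made earlier |  |
| red | 0.020 M | 0.600 mM | 100 µM |  | 6.0 min |
| teal | 0.020 M | 0.600 mM | 100 µM |  | 1.5 min |

| run | time / min | monomer in chains / % | free monomer / % |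
|---|---|---|---|
| Tuesday's | 1.00 | 3.2 | 85.6 |
| Tuesday's | 2.00 | 8.6 | 68.9 |
| Tuesday's | 3.00 | 14.5 | 55.5 |
| Tuesday's | 4.00 | 20.6 | 43.7 |
| Tuesday's | 5.00 | 23.5 | 34.0 |
| Tuesday's | 6.00 | 26.2 | 27.4 |
| Monday's | 0.500 | 1.6 | 93.0 |
| Monday's | 0.833 | 2.6 | 88.1 |
| Monday's | 1.33 | 5.3 | 79.0 |
| Monday's | 2.00 | 10.5 | 69.2 |
| Monday's | 4.00 | 21.4 | 41.9 |
| Monday's | 6.00 | 27.9 | 26.6 |
| Wednesday's | 1.33 | 6.9 | 76.8 |
| Wednesday's | 2.50 | 18.1 | 57.0 |
| Wednesday's | 4.00 | 28.8 | 37.4 |
| Wednesday's | 5.00 | 34.5 | 27.0 |
| Wednesday's | 6.00 | 37.0 | 21.1 |

(scatter of a reading: 0.5 percentage points)

- the average divides the monomer in chains by the number of chains begun, living and dead together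
- reactions considered so far: free monomer + initiator -> living end + monomer in chains; free monomer + living end -> monomer in chains + living end; living end + transfer agent -> dead chain; free monomer -> uncatalysed product; free monomer + initiator -> spent initiator; pre-initiator -> initiator
- the earlier runs do not show the number of chains; that part of a forecast is a guess

- which of the two ends with the longer chains by the average number of monomer units in a chain (chains begun, living or dead) ("neither" if they lie within 10%) (red / teal / neither)
- average number of monomer units in a chain (chains begun, living or dead) at the end, red
- average number of monomer units in a chain (chains begun, living or dead) at the end, teal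

You are taking over red and teal, which have one charge and differ in reading time. Monday's and Tuesday's runs have red's pre-initiator and transfer agent, and their last readings stand close together in percent. Over their last two minutes, I read that 38.3% of the free monomer lost went into chains, a selectivity carrying the scatter of the readings. Add that share of the free monomer left to the monomer in chains, averaging their last readings, and you get 37.4% of the charge. This is the chain ceiling, my own estimate of where monomer in chains stops while that share holds, and in red it is 7.48 mM. Keep to the reading times asked. The ceiling estimates the top of the fraction that makes the average, and the runs do not show the number of chains beneath it. So the ceiling gives no length by itself.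

The forecast says red, with 77 (54 to 170) for red and 26 (15 to 60) for teal, and adds “Red is longer whatever the chain count”.

The flask gives 199 for red and 156 for teal, so red ends longer.

    free monomer + initiator → living end + monomer in chains (k = 400 /M/min)
    free monomer + living end → monomer in chains + living end, rate k2*[living end]*[free monomer] (k = 18000 /M/min)
    living end + transfer agent → dead chain (kL = 1300 /M/min)
    free monomer → uncatalysed product (k = 0.130 /min)
    free monomer + initiator → spent initiator (k = 19.0 /M/min)
    pre-initiator → initiator (k = 0.0620 /min)

Red's average already stood at 204 at 3.00 min. Divide the ceiling by the flask's chains begun, living and dead together. For red left to 60.0 min, that gives 106, and the flask gives 106. For teal left to 15.0 min, it gives 142, and the flask gives 139.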